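**Retrosynthetic overview** (isochromene numbering: C1, O2, C3, C4, C4a, C5–C8, C8a)
1. The plan rests on ring B, the carbocycle C4a–C5–C6–C7–C8–C8a. Its oxygen-bearing quaternary C7 stands 1,4 to C4a across the C8–C8a link, and C8a carries the aldehyde-level C1: the pattern of a furan oxygen bridging a six-membered ring made from a 2,5-dimethylfuran and an enal.
2. Cut last: the aryl O–Si bonds, the side-chain alkene (cross-metathesis of a 3-propenyl group with an allylic diacetate) and the C7 O–acyl bond (protected orsellinoyl chloride on the C7 alkoxide).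
3. Ring A (pyran) is cut at C3–C4 and O2–C1: acylation of the C4 methyl of a C1-(dimethylamino)methylene dienone with a crotonic N-methoxy-N-methylamide, then closure by addition–elimination at C1.
4. The C6 carbonyl comes from the C5=C6 alkene (directed epoxidation, palladium-mediated 1,2-hydride shift); the C7 hydroxyl and C4a=C8a come from E1cB opening of the C4a–O bond of the bridge.
5. Ring B is made first by the enantioselective [4+2] of 2,5-dimethylfuran and acrolein (C7–C8 and C4a–C8a), ring A second; the orsellinate ring is bought.

Key step: step 1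

Assumption: the sense of face selection of the oxazaborolidinium catalyst on acrolein with this furan is not established; the (S)-configured catalyst is written, and the equally available (R)-configured catalyst is used instead if the first assignment of 4 shows the antipode.

**Route**

Step 1
Reactants: 1 2,5-dimethylfuran; 2 acrolein (prop-2-enal)
Product: 4 (5S)-5-hydroxy-2,5-dimethylcyclohexa-1,3-diene-1-carbaldehyde, via endo cycloadduct 3 (not isolated)
Conditions: B-(2-methylphenyl)oxazaborolidine of (S)-α,α-diphenylprolinol, C24H24BNO (20 mol%), HN(SO2CF3)2 (18 mol%), 1 (3 equiv), CH2Cl2, −78 °C; then DBU (1.5 equiv), −78 → 0 °C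
Reagents that add atoms: none
Why: Acrolein bound through its formyl oxygen to the cationic boron adds across the 2,5-termini of the furan in a concerted, asynchronous [4+2] cycloaddition; the closest known reactions are the Lewis-acid-catalysed addition of this same pair at low temperature and the enantioselective Diels–Alder reactions of furans with 2-haloacroleins and acrylates under chiral oxazaborolidine-type boron Lewis acids. Ring B closes by intermolecular cycloaddition, forming C7–C8 and C4a–C8a, and the furan oxygen becomes the bridge. C7 and C4a are set together by the open enantioface of the bound acrolein (the other lies over an aryl group of the catalyst) in combination with the endo approach, and C8a by the endo transition state. The step needs two selectivities: face selection and a high endo:exo ratio, because endo and exo adducts grown on the same acrolein face carry antipodal bridgeheads and would give antipodal 4 once C8a is flattened. Kinetic control at −78 °C under cationic activation and the absence of 3,4-substituents on the furan should favour endo, and the symmetry of the furan removes any regiochemical question. DBU then arrests the catalyst and removes the C8a proton, which is β only to the C4a–O bond, so E1cB opening gives 4 with the C7 oxygen and configuration untouched before cycloreversion or dehydrative aromatisation can intervene.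

Step 2
Reactants: 4
Product: 5 (1R,5S,6R)-5-hydroxy-2,5-dimethyl-7-oxabicyclo[4.1.0]hept-2-ene-3-carbaldehyde
Conditions: VO(acac)2 (3 mol%), t-BuOOH (1.3 equiv, decane), CH2Cl2, 0 °C
Reagents that add atoms: tert-butyl hydroperoxide, CC(C)(C)OO
Why: Hydroxyl-directed vanadium epoxidation delivers oxygen from the C7 vanadium alkoxide to the allylic C5=C6 alkene on the face syn to the hydroxyl, which sets C5 and C6 (both erased later), while the tetrasubstituted, aldehyde-conjugated C4a=C8a alkene is inert.

Step 3
Reactants: 5
Product: 6 (5S)-5-hydroxy-2,5-dimethyl-4-oxocyclohex-1-ene-1-carbaldehyde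
Conditions: Pd(PPh3)4 (5 mol%), THF, 0 °C → rt
Reagents that add atoms: none
Why: Zerovalent palladium ionises the allylic C5–O bond of the vinyl epoxide to a π-allylpalladium alkoxide, and a 1,2-hydride shift from C6 through a palladium hydride gives the C6 ketone (the palladium-catalysed isomerisation of 1,3-diene monoepoxides to ketones); C7 carries no hydrogen and is untouched, and 6 should exist largely as its C1 enol, a vinylogous acid.

Step 4
Reactants: 6
Product: 7 (4E,6S)-4-[(dimethylamino)methylidene]-6-hydroxy-3,6-dimethylcyclohex-2-en-1-one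
Conditions: Me2NH (2 M in THF, 2 equiv), 4 Å MS, CH2Cl2, rt
Reagents that add atoms: dimethylamine, CNC
Why: Enaminone formation from a hydroxymethylene ketone and a secondary amine takes place at the unhindered aldehyde carbon C1, masking the acidic enol and the aldehyde as a push–pull dienaminone and leaving the C4 methyl as the only enolisable position.

Step 5
Reactants: 8 (E)-but-2-enoyl chloride
Product: 9 (E)-N-methoxy-N-methylbut-2-enamide
Conditions: MeNHOMe·HCl (1.1 equiv), Et3N (2.2 equiv), CH2Cl2, 0 °C
Reagents that add atoms: N,O-dimethylhydroxylamine hydrochloride, CNOC.Cl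
Why: Acylation of the amine by the acid chloride (amide formation) should be faster than conjugate addition at 0 °C, and the E alkene is not touched.

Step 6
Reactants: 7; 9 (E)-N-methoxy-N-methylbut-2-enamide
Product: 11 (7S)-7-hydroxy-7-methyl-3-[(E)-prop-1-enyl]-7,8-dihydro-6H-isochromen-6-one, via acylated enaminone 10 (not isolated)
Conditions: LiN(i-Pr)2 (2.3 equiv), THF, −78 °C; 9 (1.3 equiv), −78 → −20 °C; then 2 M HCl, THF, rt
Reagents that add atoms: none
Why: Two equivalents of base give the C7 alkoxide and the cross-conjugated dienolate of the C4 methyl (C7 is quaternary, so no other α- or γ-hydrogen exists), and attack through the methylene terminus on the N-methoxy-N-methylamide keeps the dienaminone conjugation and stops at the chelated tetrahedral adduct (γ-acylation of a vinylogous amide enolate); acid then releases ketone 10, whose C3 enol oxygen displaces dimethylamine at C1 by addition–elimination and closes the pyran.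

Step 7
Reactants: 12 orsellinic acid (2,4-dihydroxy-6-methylbenzoic acid)
Product: 13 tert-butyldimethylsilyl 2,4-bis(tert-butyldimethylsilyloxy)-6-methylbenzoate
Conditions: TBSCl (4 equiv), imidazole (8 equiv), DMAP (cat.), DMF, 50 °C
Reagents that add atoms: tert-butyldimethylsilyl chloride, CC(C)(C)[Si](C)(C)Cl
Why: Exhaustive silylation covers both phenols and the carboxylic acid, warming and DMAP being included for the hydrogen-bonded ortho phenol.

Step 8
Reactants: 13
Product: 14 2,4-bis(tert-butyldimethylsilyloxy)-6-methylbenzoyl chloride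
Conditions: (COCl)2 (1.2 equiv), DMF (cat.), CH2Cl2, 0 °C → rt; used crude
Reagents that add atoms: oxalyl chloride, O=C(Cl)C(=O)Cl
Why: The chloroiminium reagent from oxalyl chloride and DMF converts the silyl ester directly into the acid chloride under neutral conditions, releasing the silyl chloride and no HCl, so the two aryl silyl ethers survive.

Step 9
Reactants: 11; 14
Product: 15 [(7S)-7-methyl-6-oxo-3-[(E)-prop-1-enyl]-7,8-dihydro-6H-isochromen-7-yl] 2,4-bis(tert-butyldimethylsilyloxy)-6-methylbenzoate
Conditions: LiN(SiMe3)2 (1.05 equiv), THF, −78 °C; then 14 (1.3 equiv), −78 → 0 °C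
Reagents that add atoms: none
Why: The tertiary α-ketol hydroxyl is the most acidic site of 11, and its lithium alkoxide should be acylated by the doubly ortho-substituted aroyl chloride where the neutral alcohol would not be (acylation of a lithium tert-alkoxide with a hindered acid chloride); no bond to the C7 carbon is broken, so its configuration is kept.

Step 10
Reactants: 15; 16 (Z)-but-2-ene-1,4-diyl diacetate
Product: 17 [(7S)-3-[(E)-3-acetyloxyprop-1-enyl]-7-methyl-6-oxo-7,8-dihydro-6H-isochromen-7-yl] 2,4-bis(tert-butyldimethylsilyloxy)-6-methylbenzoate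
Conditions: second-generation Hoveyda–Grubbs catalyst RuCl2(H2IMes)(=CH–C6H4-2-O-i-Pr) (10 mol%), 16 (5 equiv), CH2Cl2, 40 °C
Reagents that add atoms: none
Why: Olefin cross-metathesis exchanges the methyl terminus of the 1,2-disubstituted propenyl group for CH2OAc from the excess symmetrical diacetate, the trisubstituted ring alkenes and enol ethers being inert, and the conjugated product is expected as the E isomer under thermodynamic control.

Step 11
Reactants: 17
Product: 18 [(7S)-3-[(E)-3-acetyloxyprop-1-enyl]-7-methyl-6-oxo-7,8-dihydro-6H-isochromen-7-yl] 2,4-dihydroxy-6-methylbenzoate (target)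
Conditions: HF·pyridine, pyridine, THF, 0 °C → rt
Reagents that add atoms: none
Why: Fluoride-mediated cleavage of the two aryl silyl ethers under buffered, weakly acidic conditions should leave the allylic acetate, the hindered benzoate, the C7 centre and the pyran core unchanged.

**Compound list**
1 | 2,5-dimethylfuran | Cc1ccc(C)o1 | starting material
2 | acrolein (prop-2-enal) | C=CC=O | starting material
3 | (1S,2S,4S)-1,4-dimethyl-7-oxabicyclo[2.2.1]hept-5-ene-2-carbaldehyde (formyl endo) | C[C@]12C=C[C@](C)(O1)[C@@H](C=O)C2 | intermediate (not isolated)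
4 | (5S)-5-hydroxy-2,5-dimethylcyclohexa-1,3-diene-1-carbaldehyde | C[C@@]1(O)C=CC(C)=C(C=O)C1 | intermediate
5 | (1R,5S,6R)-5-hydroxy-2,5-dimethyl-7-oxabicyclo[4.1.0]hept-2-ene-3-carbaldehyde (epoxide syn to OH) | C[C@@]1(O)[C@@H]2O[C@@H]2C(C)=C(C=O)C1 | intermediate
6 | (5S)-5-hydroxy-2,5-dimethyl-4-oxocyclohex-1-ene-1-carbaldehyde (drawn as the keto–enal tautomer) | C[C@@]1(O)C(=O)CC(C)=C(C=O)C1 | intermediate
7 | (4E,6S)-4-[(dimethylamino)methylidene]-6-hydroxy-3,6-dimethylcyclohex-2-en-1-one | C[C@@]1(O)C(=O)C=C(C)/C(=C/N(C)C)C1 | intermediate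
8 | (E)-but-2-enoyl chloride | C/C=C/C(Cl)=O | starting material
9 | (E)-N-methoxy-N-methylbut-2-enamide | C/C=C/C(=O)N(C)OC | intermediate
10 | (4E,6S)-4-[(dimethylamino)methylidene]-6-hydroxy-6-methyl-3-[(E)-2-oxopent-3-enyl]cyclohex-2-en-1-one | C[C@@]1(O)C(=O)C=C(CC(=O)/C=C/C)/C(=C/N(C)C)C1 | intermediate (not isolated)
11 | (7S)-7-hydroxy-7-methyl-3-[(E)-prop-1-enyl]-7,8-dihydro-6H-isochromen-6-one | C/C=C/C1=CC2=CC(=O)[C@@](C)(O)CC2=CO1 | intermediate
12 | orsellinic acid (2,4-dihydroxy-6-methylbenzoic acid) | Cc1cc(O)cc(O)c1C(=O)O | starting material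
13 | tert-butyldimethylsilyl 2,4-bis(tert-butyldimethylsilyloxy)-6-methylbenzoate | Cc1cc(O[Si](C)(C)C(C)(C)C)cc(O[Si](C)(C)C(C)(C)C)c1C(=O)O[Si](C)(C)C(C)(C)C | intermediate
14 | 2,4-bis(tert-butyldimethylsilyloxy)-6-methylbenzoyl chloride | Cc1cc(O[Si](C)(C)C(C)(C)C)cc(O[Si](C)(C)C(C)(C)C)c1C(Cl)=O | intermediate
15 | [(7S)-7-methyl-6-oxo-3-[(E)-prop-1-enyl]-7,8-dihydro-6H-isochromen-7-yl] 2,4-bis(tert-butyldimethylsilyloxy)-6-methylbenzoate | C/C=C/C1=CC2=CC(=O)[C@@](C)(OC(=O)c3c(C)cc(O[Si](C)(C)C(C)(C)C)cc3O[Si](C)(C)C(C)(C)C)CC2=CO1 | intermediate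
16 | (Z)-but-2-ene-1,4-diyl diacetate | CC(=O)OC/C=C\COC(C)=O | starting material
17 | [(7S)-3-[(E)-3-acetyloxyprop-1-enyl]-7-methyl-6-oxo-7,8-dihydro-6H-isochromen-7-yl] 2,4-bis(tert-butyldimethylsilyloxy)-6-methylbenzoate | CC(=O)OC/C=C/C1=CC2=CC(=O)[C@@](C)(OC(=O)c3c(C)cc(O[Si](C)(C)C(C)(C)C)cc3O[Si](C)(C)C(C)(C)C)CC2=CO1 | intermediate
18 | [(7S)-3-[(E)-3-acetyloxyprop-1-enyl]-7-methyl-6-oxo-7,8-dihydro-6H-isochromen-7-yl] 2,4-dihydroxy-6-methylbenzoate | CC(=O)OC/C=C/C1=CC2=CC(=O)[C@@](C)(OC(=O)c3c(C)cc(O)cc3O)CC2=CO1 | target

**Step count**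
Total: 11 steps. Longest linear sequence: 8 steps (1, 2, 3, 4, 6, 9, 10, 11).

**Steps most likely to fail**

Step 1. The enantiomeric purity of 4 may be lost in three ways: a leak into the exo transition state, which feeds the antipode; catalyst-mediated cycloreversion and re-addition before the quench; or weak face discrimination on an α-unsubstituted enal. Fallback, setting out from 1 and 2 and returning at 4: 2 is brominated (Br2, CH2Cl2, −78 °C) to 2,3-dibromopropanal F1, and Et3N removes HBr to give 2-bromoprop-2-enal F2. F2 is added to 1 at −78 °C under the B-butyl oxazaborolidinone of N-tosyltryptophan (C22H25BN2O4S, antipode chosen to give the (1S,4S) bridgeheads), a dienophile and catalyst class for which furan itself is known to react with high exo-formyl and face selectivity. This should give (1S,2S,4S)-2-bromo-1,4-dimethyl-7-oxabicyclo[2.2.1]hept-5-ene-2-carbaldehyde F3. Zn dust (THF, aqueous NH4Cl, 0 °C) then reduces the C8a–Br bond to a zinc enolate, which expels the bridging oxygen from C4a and gives 4 without any base-labile C8a proton being involved.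

Step 6. The dienolate may be acylated at C5 instead of the C4 methylene, may add in conjugate fashion to the unsaturated amide, or may simply be quenched by proton transfer from the crotonyl methyl. Fallback, setting out from 6 (with 8) and returning at 11: TMSOTf and Et3N (CH2Cl2, 0 °C) convert 6 into trimethyl-[(E)-[(5S)-5-methyl-2-methylidene-4,5-bis(trimethylsilyloxy)cyclohex-3-en-1-ylidene]methoxy]silane F4. The terminal methylene of this neutral bis(silyl enol ether) is acylated by acid chloride 8 (CH2Cl2, −78 °C → rt), a vinylogous Mukaiyama-type acylation of the kind known for 1,3-bis(silyloxy)-1,3-dienes with acid chlorides. Aqueous acid then gives (5S)-5-hydroxy-5-methyl-4-oxo-2-[(E)-2-oxopent-3-enyl]cyclohex-1-ene-1-carbaldehyde F5, which loses water in the same acid and closes to 11.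

Step 3. The π-allylpalladium alkoxide may lose a proton instead of shifting hydride, giving a dienol that dehydrates to an aromatic aldehyde. Fallback, setting out from 5 and returning at 6: hydrogenolysis of the allylic C5–O bond with Pd2(dba)3·CHCl3, PBu3, HCO2H and Et3N (dioxane, rt), the known formate reduction of γ,δ-epoxy-α,β-unsaturated carbonyl compounds, should give (4R,5S)-4,5-dihydroxy-2,5-dimethylcyclohex-1-ene-1-carbaldehyde F6. Dess–Martin periodinane (CH2Cl2, NaHCO3, 0 °C) then oxidises the secondary C6 alcohol beside the tertiary one to give 6.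

**Further compounds**
F1 | step 1 | 2,3-dibromopropanal (racemic) | O=CC(Br)CBr
F2 | step 1 | 2-bromoprop-2-enal | C=C(Br)C=O
F3 | step 1 | (1S,2S,4S)-2-bromo-1,4-dimethyl-7-oxabicyclo[2.2.1]hept-5-ene-2-carbaldehyde (formyl exo) | C[C@]12C=C[C@](C)(O1)[C@@](C=O)(Br)C2
F4 | step 6 | trimethyl-[(E)-[(5S)-5-methyl-2-methylidene-4,5-bis(trimethylsilyloxy)cyclohex-3-en-1-ylidene]methoxy]silane | C[C@@]1(O[Si](C)(C)C)C(O[Si](C)(C)C)=CC(=C)/C(=C/O[Si](C)(C)C)C1
F5 | step 6 | (5S)-5-hydroxy-5-methyl-4-oxo-2-[(E)-2-oxopent-3-enyl]cyclohex-1-ene-1-carbaldehyde | C[C@@]1(O)C(=O)CC(CC(=O)/C=C/C)=C(C=O)C1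
F6 | step 3 | (4R,5S)-4,5-dihydroxy-2,5-dimethylcyclohex-1-ene-1-carbaldehyde | C[C@@]1(O)[C@H](O)CC(C)=C(C=O)C1
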